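**Plan**
1. Retrosynthetic cuts, in order: C5–OOH (a Schenck ene step, which returns C4=C15 to C4=C5); the acyl C–O bonds at O8 and O3; C7–C11 (the acrylate unit C11–C13); then the angular methyl is folded back into a cyclopropane (C5–C14 re-formed) and C10–C14 and C5–C14 are cut together; last, C4–C15.
2. Forward: ring A (C1–C5, C10) and ring B (C5–C10) both come intact from 6-methoxy-1-tetralone. C15 is added and Birch reduction leaves C5=C10. A CH2 unit closes the only new ring (C5–C10–C14), which is reopened at C5–C14 to leave methyl C14 on C10 and C4=C5. Ring B is then functionalised, and O2 is added last.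
3. Enabling feature: O3 in ring A is homoallylic to the ring-fusion bond (C3–C4–C5=C10) and lies on the same β face as methyl C14 on C10. A carbenoid held on O3 can therefore deliver C14. Once C3 is a ketone it enolises towards C4, so it can expel C14 from C5 and from no other carbon.
4. Stereochemistry: C3 and C4 come from a reagent-controlled hydroboration. C3 is relayed to C5 and C10 in the cyclopropanation. The 10β-methyl then restores C3 (α-face hydride) and sets C7 (equatorial, by equilibration), C8 (α-face hydride) and C5 (α-face singlet oxygen).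

Key step: step 5

Numbering: eudesmane numbers are used for all bicyclic compounds. Ring A is C1–C5 and C10, ring B is C5–C10, C14 is the methyl on C10, C15 is the carbon on C4, and C11–C13 is the acrylate. β is the face of C14.
Assumption: the borane derived from (+)-α-pinene is taken to attack alkene 4 on the same face as in 1-methylcyclohexene, which corresponds to 3S,4S. If the sense proves opposite, the reagent from (−)-α-pinene is used and nothing else changes.

**Step 1**
Reactants: 1 6-methoxy-1-tetralone; 2 methylmagnesium bromide
Product: 4 7-methoxy-4-methyl-1,2-dihydronaphthalene, via tertiary benzylic alcohol 3 (not isolated)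
Conditions: MeMgBr, THF, 0 °C to rt; then 2 M HCl, rt
Reagents that add atoms: methylmagnesium bromide, C[Mg]Br
Why: Grignard 1,2-addition gives a tertiary benzylic alcohol whose ionisation is helped by the para methoxy group, so E1 dehydration during the acidic work-up should give the conjugated endocyclic C3=C4 alkene; no stereocentre is formed.

**Step 2**
Reactants: 4 7-methoxy-4-methyl-1,2-dihydronaphthalene
Product: 6 (1S,2S)-6-methoxy-1-methyl-1,2,3,4-tetrahydronaphthalen-2-ol (3β-OH, 4α-CH3), via isopinocampheylalkylborane 5 (not isolated)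
Conditions: (IpcBH2)2·TMEDA [from (+)-α-pinene], BF3·OEt2, THF, rt; 4, −25 °C; then NaOH, H2O2, 0 °C to rt
Reagents that add atoms: hydrogen peroxide, OO
Why: In this asymmetric hydroboration–oxidation of a trisubstituted alkene, boron goes to the non-benzylic C3, syn addition places O3 and C15 trans, the terpene ligand selects the alkene face (3S,4S), oxidation retains configuration, and recrystallisation of 6 should remove residual enantiomer.

**Step 3**
Reactants: 6 (1S,2S)-6-methoxy-1-methyl-1,2,3,4-tetrahydronaphthalen-2-ol
Product: 7 (1S,2S)-6-methoxy-1-methyl-1,2,3,4,5,8-hexahydronaphthalen-2-ol (C5=C10 and enol ether C7=C8)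
Conditions: Li, NH3 (l), THF–t-BuOH, −33 °C
Reagents that add atoms: none
Why: Birch reduction of an anisole leaves the double bonds on the donor-bearing carbons, that is the enol ether C7=C8(OMe) and the tetrasubstituted C5=C10, and the lithium alkoxide at O3 and the C3 and C4 centres are not affected.

**Step 4**
Reactants: 7 Birch dienol ether; 8 ethylene glycol
Product: 9 (5'S,6'S)-5'-methyl-3',4',5',6',7',8'-hexahydro-1'H-spiro[1,3-dioxolane-2,2'-naphthalen]-6'-ol (3β-hydroxy-4α-methyl-5(10)-octalin, C8 as dioxolane)
Conditions: HOCH2CH2OH, PPTS (cat.), CH2Cl2, rt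
Reagents that add atoms: ethylene glycol, OCCO
Why: In this acid-catalysed acetal exchange, C7 of the enol ether is protonated, the C8 oxocarbenium ion takes up the diol and methanol is lost, under conditions too mild to move the tetrasubstituted C5=C10 alkene, which is the usual behaviour of Birch dienol ethers.

**Step 5**
Reactants: 9 homoallylic alcohol ketal; 10 diiodomethane
Product: 12 3β-hydroxy-4α-methyl-5β,10β-methanodecalin with C8 as dioxolane (cyclopropane C5–C10–C14 on the β face), via ethylzinc alkoxide 11 (not isolated)
Conditions: Et2Zn, CH2I2, CH2Cl2, −10 °C to rt; aq NH4Cl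
Reagents that add atoms: diiodomethane, ICI
Why: Et2Zn first turns O3 into the ethylzinc alkoxide 11, further Et2Zn exchanges with CH2I2 to give EtZnCH2I, and the carbenoid bound to the alkoxide transfers CH2 to C5=C10 through the concerted butterfly transition state, so C10–C14 and C5–C14 form together. The closest known reaction type is the Furukawa variant of the Simmons–Smith cyclopropanation directed by a homoallylic hydroxyl, as practised on 3-hydroxy-5(10)-unsaturated 19-norsteroids. The one new ring, the three-membered ring C5–C10–C14, closes in a single suprafacial [2+1] methylene transfer, so both new bonds lie on one face. C5 and C10 are both controlled by the C3 carbinol centre: A(1,2) strain with C6H2 makes the 4α-methyl pseudoaxial, its trans partner O3 is then pseudoaxial on the β face above C5, and the zinc tether reaches only that face while the methyl screens the α face. The step needs face selectivity and sufficient reactivity at a tetrasubstituted alkene. Both are secured because this electron-rich alkene is the only C=C present, the carbenoid is held next to it, and the two ketal oxygens sit on opposite faces and add no bias.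

**Step 6**
Reactants: 12 cyclopropyl alcohol
Product: 13 4-methyl-5β,10β-methanodecalin-3-one with C8 as dioxolane
Conditions: (n-Pr)4NRuO4 (cat.), NMO, 4 Å MS, CH2Cl2, rt
Reagents that add atoms: none
Why: Ley–Griffith oxidation is neutral, so the ketal and the cyclopropane should survive; the C3 centre has passed on its chirality and is converted into the carbonyl that will direct the ring opening (epimerisation at C4 is of no consequence).

**Step 7**
Reactants: 13 β-cyclopropyl ketone
Product: 16 4,10β-dimethyl-4-octalin-3-one with C8 as dioxolane (C14 now the angular methyl, C4=C5), via potassium enolate 14 (not isolated), via potassium dienolate 15 (not isolated)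
Conditions: KOt-Bu, DMSO–t-BuOH, argon, 80 °C; then H2O
Reagents that add atoms: none
Why: Proposed new method: in base only the C3 ketone can be activated, because the C8 dioxolane is inert, whereas an acid strong enough to open the ring would ionise the ketal and let an enol ether towards C9 expel C14 from C10, the wrong bond; the fully formed C3–C4 enolate 14 is a vinylogous cyclopropanolate whose π system is aligned with the exocyclic C5–C14 bond (C5–C10 lies in its nodal plane), so electron push from O3 breaks C5–C14, the departing C14 is protonated by t-BuOH, relief of ring strain and formation of dienolate 15 drive the step, and the unbuffered aqueous quench lets the ketone settle as the conjugated 4-en-3-one; the closest known reaction types are the acid-induced isomerisation of 5,19-cyclo-3-keto steroids to 10-methyl-4-en-3-ones and the base-induced cleavage of cyclopropanols at the least substituted ring carbon.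

**Step 8**
Reactants: 16 enone ketal
Product: 17 3β-hydroxy-4,10β-dimethyl-4-octalin with C8 as dioxolane
Conditions: NaBH4, CeCl3·7H2O, MeOH, −78 to −20 °C
Reagents that add atoms: none
Why: In this Luche 1,2-reduction hydride adds axially from the α face, away from the 10β-methyl, as with 4-en-3-one steroids, which restores the pseudoequatorial 3β-alcohol while the dioxolane keeps C8 out of the reaction.

**Step 9**
Reactants: 17 allylic alcohol; 18 isobutyric anhydride
Product: 19 3β-isobutyryloxy-4,10β-dimethyl-4-octalin with C8 as dioxolane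
Conditions: (i-PrCO)2O, DMAP (cat.), pyridine, rt
Reagents that add atoms: isobutyric anhydride, CC(C)C(=O)OC(=O)C(C)C
Why: DMAP-catalysed acylation takes place at oxygen and therefore retains the C3 configuration.

**Step 10**
Reactants: 19 isobutyrate ketal
Product: 20 3β-isobutyryloxy-4,10β-dimethyl-4-octalin-8-one
Conditions: PPTS, acetone–H2O, 50 °C
Reagents that add atoms: water, O
Why: This mild acid-catalysed ketal hydrolysis uses a buffered acid too weak to ionise the allylic ester, and the freed C8 ketone cannot conjugate with C4=C5 because the quaternary C10 lies between them.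

**Step 11**
Reactants: 21 methyl acrylate
Product: 22 methyl 2-iodo-3-nitropropanoate (racemic)
Conditions: I2, N2O4, Et2O, 0 °C
Reagents that add atoms: iodine, II; dinitrogen tetroxide, O=[N+]([O-])[N+](=O)[O-]
Why: In this radical iodonitration NO2 adds to the terminal carbon and iodine caps the resulting α-ester radical, which is a standard preparative reaction of acrylates.

**Step 12**
Reactants: 22 methyl 2-iodo-3-nitropropanoate
Product: 23 methyl (E)-3-nitroacrylate
Conditions: NaOAc, Et2O, 0 °C
Reagents that add atoms: none
Why: Dehydroiodination with a weak base removes the acidic proton next to the nitro group and iodide, and should give the more stable E nitroalkene.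

**Step 13**
Reactants: 20 ketone; 23 methyl (E)-3-nitroacrylate
Product: 26 methyl 2-[(7β)-3β-isobutyryloxy-8-oxo-4,10β-dimethyl-4-octalin-7-yl]-3-nitropropanoate (7αH; C11 epimers), via pyrrolidine enamine 24 (not isolated), via iminium nitronate adduct 25 (not isolated)
Conditions: pyrrolidine, TsOH (cat.), benzene, reflux (−H2O), evaporate; 23, Et2O, −20 to 0 °C; then AcOH–NaOAc–H2O, rt
Reagents that add atoms: methyl (E)-3-nitroacrylate, COC(=O)/C=C/[N+](=O)[O-]; water, O
Why: In this Stork enamine Michael addition the enamine forms towards C7 because C9 is neopentyl, and it attacks the nitroacrylate β to the nitro group, at the future C11, a known way to attach an α-acrylate equivalent to a cyclohexanone; hydrolysis in the pyrrolidinium acetate buffer should equilibrate C7 by iminium–enamine exchange to the equatorial 7β isomer of the ring B chair locked by the axial 10β-methyl.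

**Step 14**
Reactants: 26 keto nitro ester
Product: 27 the corresponding 8β-alcohol (7αH, 8αH)
Conditions: LiBH(s-Bu)3 (L-Selectride), THF, −78 °C; AcOH, −78 °C
Reagents that add atoms: none
Why: The bulky trialkylborohydride attacks the cyclohexanone equatorially from the α face, because the β-axial path is blocked by the syn-axial 10β-methyl, and this gives the axial 8β-alcohol; the low temperature and an acidic quench before warming are meant to prevent lactonisation of the γ-hydroxy ester and loss of nitrite.

**Step 15**
Reactants: 27 hydroxy nitro ester; 28 acetic anhydride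
Product: 30 methyl 8β-acetoxy-3β-isobutyryloxyeudesma-4,11(13)-dien-12-oate, via acetoxy nitro ester 29 (not isolated)
Conditions: Ac2O, DMAP, pyridine, 0 °C to rt; then DBU, CH2Cl2, 0 °C
Reagents that add atoms: acetic anhydride, CC(=O)OC(C)=O
Why: DMAP-catalysed acetylation caps O8 before the neutral hydroxyl can attack the ester, and E1cB loss of nitrite (H11 is α to the ester, the nitro group sits on C13) then places the alkene at C11=C13 only, without affecting C7, which is no longer acidic.

**Step 16**
Reactants: 30 diene triester
Product: 31 methyl 8β-acetoxy-5α-hydroperoxy-3β-isobutyryloxyeudesma-4(15),11(13)-dien-12-oate (target)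
Conditions: O2, hν (visible), tetraphenylporphyrin (cat.), CH2Cl2, 0 °C
Reagents that add atoms: dioxygen, O=O
Why: In this Schenck ene reaction singlet oxygen ignores the electron-poor acrylate and attacks the tetrasubstituted C4=C5 from the α face, opposite the 10β-methyl; on that face only the C15 methyl hydrogens and H3α stand perpendicular to the alkene (H6α is pseudoequatorial), and H3α is deactivated by its geminal acyloxy group, so oxygen should bind C5 and hydrogen should leave C15, as known for eudesm-4-enes.

**Compound list**
1 | 6-methoxy-1-tetralone | COc1ccc2c(c1)CCCC2=O | starting material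
2 | methylmagnesium bromide | C[Mg]Br | starting material
3 | 6-methoxy-1-methyl-1,2,3,4-tetrahydronaphthalen-1-ol (racemic) | COc1ccc2c(c1)CCCC2(C)O | intermediate
4 | 7-methoxy-4-methyl-1,2-dihydronaphthalene | COc1ccc2c(c1)CCC=C2C | intermediate
5 | [(1R,2S)-6-methoxy-1-methyltetralin-2-yl](isopinocampheyl)borane | C[C@H]1[C@H](B[C@H]3CCc4cc(OC)ccc4[C@@H]3C)C[C@@H]2C[C@H]1C2(C)C | intermediate
6 | (1S,2S)-6-methoxy-1-methyl-1,2,3,4-tetrahydronaphthalen-2-ol | C[C@@H]1[C@@H](O)CCc2cc(OC)ccc12 | intermediate
7 | (1S,2S)-6-methoxy-1-methyl-1,2,3,4,5,8-hexahydronaphthalen-2-ol | C[C@@H]1[C@@H](O)CCC2=C1CC=C(OC)C2 | intermediate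
8 | ethylene glycol | OCCO | starting material
9 | 3β-hydroxy-4α-methyl-5(10)-octalin, C8 dioxolane | C[C@@H]1[C@@H](O)CCC2=C1CCC3(C2)OCCO3 | intermediate
10 | diiodomethane | ICI | starting material
11 | ethylzinc alkoxide of 9 | C[C@@H]1[C@@H](O[Zn]CC)CCC2=C1CCC3(C2)OCCO3 | intermediate
12 | 3β-hydroxy-4α-methyl-5β,10β-methanodecalin, C8 dioxolane | C[C@@H]1[C@@H](O)CC[C@@]23C[C@@]12CCC4(C3)OCCO4 | intermediate
13 | 4α-methyl-5β,10β-methanodecalin-3-one, C8 dioxolane | C[C@@H]1C(=O)CC[C@@]23C[C@@]12CCC4(C3)OCCO4 | intermediate
14 | potassium C3–C4 enolate of 13 | CC1=C([O-])CC[C@@]23C[C@@]12CCC4(C3)OCCO4.[K+] | intermediate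
15 | potassium 3,5-dienolate of 16 | CC1=C([O-])CC[C@]2(C)CC3(OCCO3)CC=C12.[K+] | intermediate
16 | 4,10β-dimethyl-4-octalin-3-one, C8 dioxolane | CC1=C2CCC3(OCCO3)C[C@@]2(C)CCC1=O | intermediate
17 | 3β-hydroxy-4,10β-dimethyl-4-octalin, C8 dioxolane | CC1=C2CCC3(OCCO3)C[C@@]2(C)CC[C@@H]1O | intermediate
18 | isobutyric anhydride | CC(C)C(=O)OC(=O)C(C)C | starting material
19 | 3β-isobutyryloxy-4,10β-dimethyl-4-octalin, C8 dioxolane | CC1=C2CCC3(OCCO3)C[C@@]2(C)CC[C@@H]1OC(=O)C(C)C | intermediate
20 | 3β-isobutyryloxy-4,10β-dimethyl-4-octalin-8-one | CC1=C2CCC(=O)C[C@@]2(C)CC[C@@H]1OC(=O)C(C)C | intermediate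
21 | methyl acrylate | C=CC(=O)OC | starting material
22 | methyl 2-iodo-3-nitropropanoate | COC(=O)C(I)C[N+](=O)[O-] | intermediate
23 | methyl (E)-3-nitroacrylate | COC(=O)/C=C/[N+](=O)[O-] | intermediate
24 | C7=C8 pyrrolidine enamine of 20 | CC1=C2CC=C(N3CCCC3)C[C@@]2(C)CC[C@@H]1OC(=O)C(C)C | intermediate
25 | C8 iminium / C13 nitronate Michael adduct | CC1=C2CC(C(C=[N+]([O-])[O-])C(=O)OC)C(=[N+]3CCCC3)C[C@@]2(C)CC[C@@H]1OC(=O)C(C)C | intermediate
26 | 7β-[1-methoxycarbonyl-2-nitroethyl]-8-ketone (C11 epimers) | CC1=C2C[C@H](C(C[N+](=O)[O-])C(=O)OC)C(=O)C[C@@]2(C)CC[C@@H]1OC(=O)C(C)C | intermediate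
27 | 8β-alcohol of 26 | CC1=C2C[C@H](C(C[N+](=O)[O-])C(=O)OC)[C@H](O)C[C@@]2(C)CC[C@@H]1OC(=O)C(C)C | intermediate
28 | acetic anhydride | CC(=O)OC(C)=O | starting material
29 | 8β-acetate of 27 | CC1=C2C[C@H](C(C[N+](=O)[O-])C(=O)OC)[C@H](OC(C)=O)C[C@@]2(C)CC[C@@H]1OC(=O)C(C)C | intermediate
30 | methyl 8β-acetoxy-3β-isobutyryloxyeudesma-4,11(13)-dien-12-oate | CC1=C2C[C@H](C(=C)C(=O)OC)[C@H](OC(C)=O)C[C@@]2(C)CC[C@@H]1OC(=O)C(C)C | intermediate
31 | methyl 8β-acetoxy-5α-hydroperoxy-3β-isobutyryloxyeudesma-4(15),11(13)-dien-12-oate | C=C(C(=O)OC)[C@H]1C[C@@]2(OO)C(=C)[C@@H](OC(=O)C(C)C)CC[C@]2(C)C[C@H]1OC(C)=O | target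

**Step count**
Total step count: 16. There are 14 steps in the main line and 2 for reagent 23.
Longest linear sequence: 14 (steps 1–10 and 13–16).

**Steps most likely to fail**

*Step 7 (base-induced ring opening).*
- Risk: the enolate may persist without breaking C5–C14 at temperatures the material tolerates, or condensation of the enolate with unreacted ketone may become faster than the cleavage.
- Fallback: it sets out from 13, returns to the route at 16, and replaces the ionic trigger with a radical one.
- Equilibrating silylation (TMSCl, Et3N, DMF, heat) gives the more substituted C3–C4 silyl enol ether F1. NBS in THF converts it into the tertiary 4-bromo ketone F2.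
- Bu3SnH with AIBN in dilute benzene then generates the C4 radical. This is a cyclopropylcarbinyl radical that can only break a bond at C5, and for reasons of orbital overlap it should break the exocyclic C5–C14 bond.
- The primary C14 radical takes hydrogen from the stannane and gives 16 under neutral conditions that leave the ketal untouched. Any material silylated towards C2 is simply reduced back to 13 and can be recycled.

*Step 14 (reduction at C8).*
- Risk: the 8β-alkoxide or alcohol may close onto the C12 ester (lactonisation), or base-induced loss of nitrite may be followed by conjugate reduction of the resulting acrylate.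
- Fallback: it sets out from 20, returns at 30, and shields C12 as a tert-butyl ester.
- tert-Butyl acrylate is iodonitrated to tert-butyl 2-iodo-3-nitropropanoate F3, which is dehydroiodinated with NaOAc to tert-butyl (E)-3-nitroacrylate F4.
- Addition of enamine 24 to F4 and hydrolysis give the keto nitro tert-butyl ester F5. LiBH(s-Bu)3 reduces it to the 8β-alcohol F6, whose ester is too hindered for ring closure.
- Acetylation gives the acetoxy nitro ester F7, and DBU gives the tert-butyl acrylate F8.
- TMSOTf with 2,6-lutidine cleaves the tert-butyl group to the silyl ester F9. Aqueous work-up gives the acrylic acid F10, and TMSCHN2 in methanol–toluene methylates it to 30.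

*Step 13 (C7–C11 bond).*
- Risk: the nitroalkene may oligomerise, early loss of nitrite may let the new alkene drift into conjugation with C8=O, or equilibration at C7 may remain incomplete.
- Fallback: it sets out from 20, returns at 30, and uses a sulfur-stabilised cation in place of the Michael acceptor.
- Thiophenol and methyl 2-bromopropanoate (K2CO3) give methyl 2-(phenylthio)propanoate F11. NCS chlorinates it to methyl 2-chloro-2-(phenylthio)propanoate F12.
- Ketone 20 is converted with LiN(i-Pr)2 and TMSCl at −78 °C into the C7=C8 silyl enol ether F13. ZnBr2-catalysed phenylthioalkylation with F12, followed by acid-catalysed equilibration of C7 (TsOH, cat.), gives the 7β sulfide keto ester F14.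
- Reduction with LiBH(s-Bu)3 and acetylation with Ac2O in the same flask give the 8β-acetoxy sulfide F15. NaIO4 oxidises sulfur without touching C4=C5 and gives the sulfoxide F16.
- Thermal syn elimination in toluene, which prefers the methyl hydrogens over the tertiary H7, gives 30.

**Further compounds**
F1 | step 7 | C3–C4 trimethylsilyl enol ether of 13 | CC1=C(O[Si](C)(C)C)CC[C@@]23C[C@@]12CCC4(C3)OCCO4
F2 | step 7 | 4-bromo-4-methyl-5β,10β-methanodecalin-3-one, C8 dioxolane (C4 epimers) | CC1(Br)C(=O)CC[C@@]23C[C@@]12CCC4(C3)OCCO4
F3 | step 14 | tert-butyl 2-iodo-3-nitropropanoate | CC(C)(C)OC(=O)C(I)C[N+](=O)[O-]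
F4 | step 14 | tert-butyl (E)-3-nitroacrylate | CC(C)(C)OC(=O)/C=C/[N+](=O)[O-]
F5 | step 14 | keto nitro tert-butyl ester (tert-butyl analogue of 26) | CC1=C2C[C@H](C(C[N+](=O)[O-])C(=O)OC(C)(C)C)C(=O)C[C@@]2(C)CC[C@@H]1OC(=O)C(C)C
F6 | step 14 | 8β-alcohol of F5 | CC1=C2C[C@H](C(C[N+](=O)[O-])C(=O)OC(C)(C)C)[C@H](O)C[C@@]2(C)CC[C@@H]1OC(=O)C(C)C
F7 | step 14 | 8β-acetate of F6 | CC1=C2C[C@H](C(C[N+](=O)[O-])C(=O)OC(C)(C)C)[C@H](OC(C)=O)C[C@@]2(C)CC[C@@H]1OC(=O)C(C)C
F8 | step 14 | tert-butyl 8β-acetoxy-3β-isobutyryloxyeudesma-4,11(13)-dien-12-oate | CC1=C2C[C@H](C(=C)C(=O)OC(C)(C)C)[C@H](OC(C)=O)C[C@@]2(C)CC[C@@H]1OC(=O)C(C)C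
F9 | step 14 | trimethylsilyl 8β-acetoxy-3β-isobutyryloxyeudesma-4,11(13)-dien-12-oate | CC1=C2C[C@H](C(=C)C(=O)O[Si](C)(C)C)[C@H](OC(C)=O)C[C@@]2(C)CC[C@@H]1OC(=O)C(C)C
F10 | step 14 | 8β-acetoxy-3β-isobutyryloxyeudesma-4,11(13)-dien-12-oic acid | CC1=C2C[C@H](C(=C)C(=O)O)[C@H](OC(C)=O)C[C@@]2(C)CC[C@@H]1OC(=O)C(C)C
F11 | step 13 | methyl 2-(phenylthio)propanoate | COC(=O)C(C)Sc1ccccc1
F12 | step 13 | methyl 2-chloro-2-(phenylthio)propanoate | COC(=O)C(C)(Cl)Sc1ccccc1
F13 | step 13 | C7=C8 trimethylsilyl enol ether of 20 | CC1=C2CC=C(O[Si](C)(C)C)C[C@@]2(C)CC[C@@H]1OC(=O)C(C)C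
F14 | step 13 | 7β-[1-methoxycarbonyl-1-(phenylthio)ethyl]-8-ketone (C11 epimers) | CC1=C2C[C@H](C(C)(Sc3ccccc3)C(=O)OC)C(=O)C[C@@]2(C)CC[C@@H]1OC(=O)C(C)C
F15 | step 13 | 8β-acetoxy sulfide | CC1=C2C[C@H](C(C)(Sc3ccccc3)C(=O)OC)[C@H](OC(C)=O)C[C@@]2(C)CC[C@@H]1OC(=O)C(C)C
F16 | step 13 | 8β-acetoxy sulfoxide | CC1=C2C[C@H](C(C)(S(=O)c3ccccc3)C(=O)OC)[C@H](OC(C)=O)C[C@@]2(C)CC[C@@H]1OC(=O)C(C)C
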